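**Retrosynthetic overview**

1. The target is a (2S)-eriodictyol unit whose ring B carbon C5' is bonded to C8'' of luteolin. The last skeletal bond is O1–C8a of the dihydropyranone ring, closed by palladium-catalysed intramolecular O-arylation of an (S)-benzylic carbinol onto a ring A bromide, on the fully assembled octa-O-benzyl seco-compound. The C2–O bond is never broken, so C2 is retained, and the base-labile flavanone is formed only after the biaryl coupling.
2. Enabling feature: C8a is the ring A carbon ortho to C4a, which carries the C4 ketone, and O1 sits on C2, so oxygen and C8a are 1,6-related through C2–C3–C4–C4a and meet in a six-membered ring. The ortho carbonyl activates the C8a–Br bond, and C8a is the only halogenated carbon because the other ortho position (C5) is oxygenated.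
3. The (S)-carbinol comes from copper-catalysed enantioselective conjugate borylation and oxidation of a 2'-bromochalcone. The chalcone comes from Claisen–Schmidt condensation of 2-bromo-4,6-bis(benzyloxy)acetophenone (from 5-bromoresorcinol) with the biaryl aldehyde.
4. The biaryl aldehyde comes from Suzuki–Miyaura coupling of 8-iodo-tetra-O-benzylluteolin (from luteolin) with the pinacol boronate of 3,4-bis(benzyloxy)-5-bromobenzaldehyde.
5. Ring order: the three luteolin rings and rings A and B are bought as arenes; the biaryl bond is made first, the dihydropyranone ring of the flavanone last, and hydrogenolysis of eight benzyl ethers ends the route.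

Key step: step 10

Assumption 1: the C5'–C8'' axis (ortho substituents O, O on one ring, O and H on the other) is taken as freely rotating at room temperature, since the target carries no axial descriptor; no axial control is attempted.

Assumption 2: (R,S)-Josiphos is taken to deliver boron to the face of C-beta that gives the (S)-boronate; if a pilot run shows the opposite sense, the enantiomeric ligand is used with no other change.

Abbreviation: Fl = 5,7-bis(benzyloxy)-2-[3,4-bis(benzyloxy)phenyl]-4-oxo-4H-chromen-8-yl (bonded through C8'').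

**Route**

Step 1
Reactants: 1 luteolin
Product: 2 5,7,3',4'-tetra-O-benzylluteolin
Conditions: BnBr (6 equiv), K2CO3, DMF, 80 °C
Reagents that add atoms: benzyl bromide, BrCc1ccccc1
Why: Williamson ether synthesis on all four phenols; excess halide and heat are used because the 5-hydroxyl is hydrogen-bonded to the C4'' carbonyl.

Step 2
Reactants: 2 5,7,3',4'-tetra-O-benzylluteolin
Product: 3 8-iodo-5,7,3',4'-tetra-O-benzylluteolin
Conditions: NIS (1.1 equiv), TFA (cat.), CH2Cl2/MeCN, 0 °C to rt
Reagents that add atoms: N-iodosuccinimide, O=C1CCC(=O)N1I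
Why: Electrophilic aromatic iodination, expected at C8'' (between the 7-benzyloxy group and the ring oxygen) as is usual for 5,7-dialkoxyflavones, rather than at C6'' between two benzyloxy groups or on the pyranone-deactivated catechol ring.

Step 3
Reactants: 4 3-bromo-4,5-dihydroxybenzaldehyde
Product: 5 3,4-bis(benzyloxy)-5-bromobenzaldehyde
Conditions: BnBr (2.5 equiv), K2CO3, DMF, 60 °C
Reagents that add atoms: benzyl bromide, BrCc1ccccc1
Why: Williamson ether synthesis of both catechol hydroxyls; the aldehyde is inert to carbonate.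

Step 4
Reactants: 5 3,4-bis(benzyloxy)-5-bromobenzaldehyde
Product: 6 3,4-bis(benzyloxy)-5-(pinacolboryl)benzaldehyde
Conditions: B2pin2 (1.2 equiv), PdCl2(dppf) (3 mol %), KOAc, 1,4-dioxane, 85 °C
Reagents that add atoms: bis(pinacolato)diboron, CC1(C)OB(OC1(C)C)B1OC(C)(C)C(C)(C)O1
Why: Miyaura borylation of the aryl bromide; acetate is too weak a base to start Suzuki coupling of product with substrate, and the aldehyde is tolerated.

Step 5
Reactants: 3 8-iodo-5,7,3',4'-tetra-O-benzylluteolin; 6 3,4-bis(benzyloxy)-5-(pinacolboryl)benzaldehyde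
Product: 7 3,4-bis(benzyloxy)-5-Fl-benzaldehyde
Conditions: Pd(OAc)2 (5 mol %), SPhos (10 mol %), K3PO4, toluene/H2O (10:1), 90 °C
Reagents that add atoms: none
Why: Suzuki–Miyaura coupling forms the C5'–C8'' biaryl bond; a dialkylbiarylphosphine is chosen because the product is a tri-ortho-substituted biaryl.

Step 6
Reactants: 8 5-bromoresorcinol
Product: 9 1-(2-bromo-4,6-dihydroxyphenyl)ethan-1-one
Conditions: AcOH, ZnCl2, 140 °C
Reagents that add atoms: acetic acid, CC(=O)O
Why: Nencki reaction (zinc chloride-mediated Friedel–Crafts C-acylation of a resorcinol by acetic acid); attack is expected at C4, para to one hydroxyl and ortho to the other, not at the more hindered C2 between the two hydroxyls.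

Step 7
Reactants: 9 1-(2-bromo-4,6-dihydroxyphenyl)ethan-1-one
Product: 10 1-[2,4-bis(benzyloxy)-6-bromophenyl]ethan-1-one
Conditions: BnBr (3 equiv), K2CO3, DMF, 70 °C
Reagents that add atoms: benzyl bromide, BrCc1ccccc1
Why: Williamson ether synthesis; heating is used so that the chelated hydroxyl ortho to the acetyl group is also alkylated.

Step 8
Reactants: 7 3,4-bis(benzyloxy)-5-Fl-benzaldehyde; 10 1-[2,4-bis(benzyloxy)-6-bromophenyl]ethan-1-one
Product: 11 (E)-2'-bromo-4',6'-bis(benzyloxy)chalcone carrying 3,4-bis(benzyloxy)-5-Fl on the beta-aryl ring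
Conditions: KOH, EtOH/THF, rt
Reagents that add atoms: none
Why: Claisen–Schmidt condensation (aldol addition then E1cB dehydration) should give the E-enone, since the aldehyde has no alpha-hydrogen and the flavone tolerates cold alkali.

Step 9
Reactants: 11 (E)-2'-bromochalcone
Product: 13 (3S)-1-[2,4-bis(benzyloxy)-6-bromophenyl]-3-[3,4-bis(benzyloxy)-5-Fl-phenyl]-3-hydroxypropan-1-one, via (3S)-3-pinacolboryl ketone 12 (not isolated)
Conditions: CuCl (5 mol %), NaOtBu (7.5 mol %), (R,S)-Josiphos [(R)-1-[(S)-2-(diphenylphosphino)ferrocenyl]ethyldicyclohexylphosphine] (6 mol %), B2pin2 (1.2 equiv), MeOH (2 equiv), THF, rt; then NaBO3·4H2O, THF/H2O, 0 °C to rt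
Reagents that add atoms: bis(pinacolato)diboron, CC1(C)OB(OC1(C)C)B1OC(C)(C)C(C)(C)O1 (boryl group of 12, lost on oxidation); sodium perborate, [Na+].[O-]OB=O (hydroxyl oxygen of 13)
Why: Copper-catalysed enantioselective conjugate borylation of a chalcone, in which the chiral diphosphine–copper boryl complex selects the face of C-beta and so sets the future C2, followed by perborate oxidation of the C–B bond with retention; the flavone enone is beta,beta-disubstituted and donor-substituted and should not react.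

Step 10
Reactants: 13 (3S)-beta-hydroxy ketone
Product: 14 (2S)-5,7-bis(benzyloxy)-2-[3,4-bis(benzyloxy)-5-Fl-phenyl]-2,3-dihydro-4H-chromen-4-one
Conditions: Pd2(dba)3 (2.5 mol %), RockPhos (6 mol %), K3PO4 (2 equiv), toluene, 60 °C
Reagents that add atoms: none
Why: Intramolecular Buchwald–Hartwig-type C–O coupling: zerovalent palladium inserts into the C8a–Br bond, which is ortho to the C4 carbonyl on C4a and therefore activated, phosphate-assisted exchange places the C2 alkoxide on divalent palladium, and reductive elimination from the seven-membered oxa-palladacycle forms O1–C8a. The closest known reaction type is the palladium-catalysed cyclisation of 3-(2-bromoaryl)propanols bearing an enantioenriched secondary carbinol to chromans, which goes with retention because the carbinol C–O bond is never broken. The dihydropyranone ring is closed in a 6-exo sense by attack of oxygen on the aryl carbon of ring A. No new stereocentre is formed: C2 keeps the (S) configuration set in step 9, and the weak, insoluble base should keep enolisation at C3, the entry to retro-aldol cleavage and E1cB ring opening, slow. The step needs C–O reductive elimination to win over beta-hydride elimination of the benzylic alkoxide and over base-induced dehydration to the chalcone; the bulky di-tert-butylbiarylphosphine, the mild temperature allowed by the ortho carbonyl, and K3PO4 in toluene are chosen for this, and site selectivity is not an issue because C8a carries the only halogen.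

Step 11
Reactants: 14 octa-O-benzyl flavanone–flavone
Product: 15 CNP0224656.1
Conditions: H2 (1 atm), 10% Pd/C, THF/MeOH, rt
Reagents that add atoms: none
Why: Hydrogenolysis of eight benzyl ethers under neutral conditions, which should not open the flavanone ring or epimerise C2; the reaction is stopped at the uptake of eight equivalents of hydrogen to spare the flavone C2''=C3'' bond and the benzylic C2–O1 bond.

**Compound list**

1 | luteolin, 2-(3,4-dihydroxyphenyl)-5,7-dihydroxy-4H-chromen-4-one | O=c1cc(-c2ccc(O)c(O)c2)oc2cc(O)cc(O)c12 | starting material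
2 | 5,7-bis(benzyloxy)-2-[3,4-bis(benzyloxy)phenyl]-4H-chromen-4-one | O=c1cc(-c2ccc(OCc3ccccc3)c(OCc3ccccc3)c2)oc2cc(OCc3ccccc3)cc(OCc3ccccc3)c12 | intermediate
3 | 5,7-bis(benzyloxy)-2-[3,4-bis(benzyloxy)phenyl]-8-iodo-4H-chromen-4-one | O=c1cc(-c2ccc(OCc3ccccc3)c(OCc3ccccc3)c2)oc2c(I)c(OCc3ccccc3)cc(OCc3ccccc3)c12 | intermediate
4 | 3-bromo-4,5-dihydroxybenzaldehyde | O=Cc1cc(O)c(O)c(Br)c1 | starting material
5 | 3,4-bis(benzyloxy)-5-bromobenzaldehyde | O=Cc1cc(OCc2ccccc2)c(OCc2ccccc2)c(Br)c1 | intermediate
6 | 3,4-bis(benzyloxy)-5-(4,4,5,5-tetramethyl-1,3,2-dioxaborolan-2-yl)benzaldehyde | O=Cc1cc(OCc2ccccc2)c(OCc2ccccc2)c(B2OC(C)(C)C(C)(C)O2)c1 | intermediate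
7 | 3,4-bis(benzyloxy)-5-{5,7-bis(benzyloxy)-2-[3,4-bis(benzyloxy)phenyl]-4-oxo-4H-chromen-8-yl}benzaldehyde | O=Cc1cc(OCc2ccccc2)c(OCc2ccccc2)c(-c2c(OCc3ccccc3)cc(OCc3ccccc3)c3c(=O)cc(-c4ccc(OCc5ccccc5)c(OCc5ccccc5)c4)oc23)c1 | intermediate
8 | 5-bromobenzene-1,3-diol (5-bromoresorcinol) | Oc1cc(O)cc(Br)c1 | starting material
9 | 1-(2-bromo-4,6-dihydroxyphenyl)ethan-1-one | CC(=O)c1c(O)cc(O)cc1Br | intermediate
10 | 1-[2,4-bis(benzyloxy)-6-bromophenyl]ethan-1-one | CC(=O)c1c(OCc2ccccc2)cc(OCc2ccccc2)cc1Br | intermediate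
11 | (2E)-1-[2,4-bis(benzyloxy)-6-bromophenyl]-3-[3,4-bis(benzyloxy)-5-{5,7-bis(benzyloxy)-2-[3,4-bis(benzyloxy)phenyl]-4-oxo-4H-chromen-8-yl}phenyl]prop-2-en-1-one | O=C(/C=C/c1cc(OCc2ccccc2)c(OCc2ccccc2)c(-c2c(OCc3ccccc3)cc(OCc3ccccc3)c3c(=O)cc(-c4ccc(OCc5ccccc5)c(OCc5ccccc5)c4)oc23)c1)c1c(OCc2ccccc2)cc(OCc2ccccc2)cc1Br | intermediate
12 | (3S)-1-[2,4-bis(benzyloxy)-6-bromophenyl]-3-[3,4-bis(benzyloxy)-5-{5,7-bis(benzyloxy)-2-[3,4-bis(benzyloxy)phenyl]-4-oxo-4H-chromen-8-yl}phenyl]-3-(4,4,5,5-tetramethyl-1,3,2-dioxaborolan-2-yl)propan-1-one | O=C(C[C@@H](c1cc(OCc2ccccc2)c(OCc2ccccc2)c(-c2c(OCc3ccccc3)cc(OCc3ccccc3)c3c(=O)cc(-c4ccc(OCc5ccccc5)c(OCc5ccccc5)c4)oc23)c1)B1OC(C)(C)C(C)(C)O1)c1c(OCc2ccccc2)cc(OCc2ccccc2)cc1Br | intermediate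
13 | (3S)-1-[2,4-bis(benzyloxy)-6-bromophenyl]-3-[3,4-bis(benzyloxy)-5-{5,7-bis(benzyloxy)-2-[3,4-bis(benzyloxy)phenyl]-4-oxo-4H-chromen-8-yl}phenyl]-3-hydroxypropan-1-one | O=C(C[C@@H](c1cc(OCc2ccccc2)c(OCc2ccccc2)c(-c2c(OCc3ccccc3)cc(OCc3ccccc3)c3c(=O)cc(-c4ccc(OCc5ccccc5)c(OCc5ccccc5)c4)oc23)c1)O)c1c(OCc2ccccc2)cc(OCc2ccccc2)cc1Br | intermediate
14 | (2S)-5,7-bis(benzyloxy)-2-[3,4-bis(benzyloxy)-5-{5,7-bis(benzyloxy)-2-[3,4-bis(benzyloxy)phenyl]-4-oxo-4H-chromen-8-yl}phenyl]-2,3-dihydro-4H-chromen-4-one | O=C1C[C@@H](c2cc(OCc3ccccc3)c(OCc3ccccc3)c(-c3c(OCc4ccccc4)cc(OCc4ccccc4)c4c(=O)cc(-c5ccc(OCc6ccccc6)c(OCc6ccccc6)c5)oc34)c2)Oc2cc(OCc3ccccc3)cc(OCc3ccccc3)c21 | intermediate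
15 | CNP0224656.1, (2S)-2-{3,4-dihydroxy-5-[2-(3,4-dihydroxyphenyl)-5,7-dihydroxy-4-oxo-4H-chromen-8-yl]phenyl}-5,7-dihydroxy-2,3-dihydro-4H-chromen-4-one | O=C1C[C@@H](c2cc(O)c(O)c(-c3c(O)cc(O)c4c(=O)cc(-c5ccc(O)c(O)c5)oc34)c2)Oc2cc(O)cc(O)c21 | target

**Step count**

Total step count: 11.
Longest linear sequence: 7 steps (steps 1, 2, 5, 8, 9, 10, 11).

**Steps most likely to fail**

1. Step 10. What may go wrong: beta-hydride elimination from the palladium alkoxide (oxidising the carbinol and reducing the C–Br bond), base-induced dehydration or retro-aldol cleavage of the aldol unit, or partial loss of configuration at C2 through ring opening of the product. Fallback, setting out from 13 and returning at 14: the ketone is taken out of play before the closure. Directed reduction (Me4NBH(OAc)3, MeCN/AcOH, −20 °C) should give the anti-configured (1S,3S)-1,3-diol F1, which can neither enolise nor cleave. Ullmann-type etherification (CuI, 3,4,7,8-tetramethyl-1,10-phenanthroline, Cs2CO3, toluene, 110 °C), in which copper alkoxides do not suffer beta-hydride loss and only the hydroxyl on the ring B carbinol can reach C8a in a six-membered ring, should give the (2S,4S)-flavan-4-ol F2. Oxidation with Dess–Martin periodinane (CH2Cl2, NaHCO3, rt) returns to 14.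

2. Step 9. What may go wrong: poor facial selectivity in the boryl transfer, because the carbonyl is twisted out of the plane of the doubly ortho-substituted ring A, or competing borylation at the C–Br bond. Fallback, setting out from 11 and returning at 13: Juliá–Colonna epoxidation (poly-D-leucine, urea–hydrogen peroxide, DBU, THF, rt) should give the trans-configured (2S,3R)-epoxy ketone F3, with the poly-leucine antipode chosen by analogy with the parent chalcone. Reductive opening of the C-alpha–O bond with the phenylselenide reagent made from PhSeSePh and NaBH4 (EtOH/THF, AcOH, 0 °C) keeps the C-beta–O bond and gives 13.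

3. Step 11. What may go wrong: over-reduction (saturation of the flavone C2''=C3'' bond) or hydrogenolysis of the benzylic C2–O1 bond competing with removal of the last benzyl ethers. Fallback, setting out from 14 and returning at 15: non-reductive Lewis-acid debenzylation with BCl3 and pentamethylbenzene as cation scavenger (CH2Cl2, −78 °C), quenched cold with methanol; the low temperature is meant to prevent ionisation of C2–O1. This fallback makes no new compound (F0).

**Further compounds**

F1 | step 10 | (1S,3S)-3-[2,4-bis(benzyloxy)-6-bromophenyl]-1-[3,4-bis(benzyloxy)-5-{5,7-bis(benzyloxy)-2-[3,4-bis(benzyloxy)phenyl]-4-oxo-4H-chromen-8-yl}phenyl]propane-1,3-diol | O[C@@H](C[C@@H](c1cc(OCc2ccccc2)c(OCc2ccccc2)c(-c2c(OCc3ccccc3)cc(OCc3ccccc3)c3c(=O)cc(-c4ccc(OCc5ccccc5)c(OCc5ccccc5)c4)oc23)c1)O)c1c(OCc2ccccc2)cc(OCc2ccccc2)cc1Br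
F2 | step 10 | (2S,4S)-5,7-bis(benzyloxy)-2-[3,4-bis(benzyloxy)-5-{5,7-bis(benzyloxy)-2-[3,4-bis(benzyloxy)phenyl]-4-oxo-4H-chromen-8-yl}phenyl]-3,4-dihydro-2H-chromen-4-ol | O[C@H]1C[C@@H](c2cc(OCc3ccccc3)c(OCc3ccccc3)c(-c3c(OCc4ccccc4)cc(OCc4ccccc4)c4c(=O)cc(-c5ccc(OCc6ccccc6)c(OCc6ccccc6)c5)oc34)c2)Oc2cc(OCc3ccccc3)cc(OCc3ccccc3)c21
F3 | step 9 | [2,4-bis(benzyloxy)-6-bromophenyl][(2S,3R)-3-(3,4-bis(benzyloxy)-5-{5,7-bis(benzyloxy)-2-[3,4-bis(benzyloxy)phenyl]-4-oxo-4H-chromen-8-yl}phenyl)oxiran-2-yl]methanone | O=C(c1c(OCc2ccccc2)cc(OCc2ccccc2)cc1Br)[C@H]7O[C@@H]7c1cc(OCc2ccccc2)c(OCc2ccccc2)c(-c2c(OCc3ccccc3)cc(OCc3ccccc3)c3c(=O)cc(-c4ccc(OCc5ccccc5)c(OCc5ccccc5)c4)oc23)c1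
F0 | step 11 | none | none
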